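Ring B, a 4,4-dimethylcyclohexane-1,3,5-trione (filicinic acid type) enol carrying the benzylic CH2 on one carbon, is cut into a four-carbon and a two-carbon piece. Heating 3-ethoxy-4,4-dimethylcyclobutenone with the triisopropylsilyl ynol ether of 3-(2,4,6-trimethoxyphenyl)propyne should assemble the whole ring in one operation: vinylketene formation, (2+2) addition, reopening and 6π closure. The step exploits the quaternary CMe2 carbon of ring B, which stops the cascade at a cyclohexa-2,4-dienone, and the oxygen on alternate ring carbons C1, C3 and C5, which the alkoxycyclobutenone and the oxygenated alkyne deliver directly. Hydrolysis, C-acetylation, arene propionylation and ketone-directed demethylation finish the target.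

Key step: step 4

Remark: ring B compounds are drawn in one enol tautomer of the trione; the target has no stereocentre, and the only stereogenic intermediate (11) is racemic and transient.

Step 1
Reactants: 1 2-methylpropanoyl chloride; 2 ethoxyethyne
Product: 4 3-ethoxy-4,4-dimethylcyclobut-2-en-1-one, via dimethylketene 3 (not isolated)
Conditions: Et3N, Et2O/hexanes, 0 °C → 35 °C
Reagents that add atoms: none
Why: Dehydrochlorination of the acid chloride by Et3N should release dimethylketene, which undergoes the known ketene–alkoxyalkyne (2+2) cycloaddition, its carbonyl carbon bonding to the unsubstituted alkyne carbon, to give the 3-alkoxycyclobutenone without any stereocentre.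

Step 2
Reactants: 5 2-(2,4,6-trimethoxyphenyl)acetic acid
Product: 6 methyl 2-(2,4,6-trimethoxyphenyl)acetate
Conditions: MeOH, H2SO4 (cat.), reflux
Reagents that add atoms: methanol, CO
Why: Fischer esterification in excess methanol should convert the unhindered arylacetic acid cleanly, the trimethoxyarene being inert to catalytic acid in methanol.

Step 3
Reactants: 6 methyl 2-(2,4,6-trimethoxyphenyl)acetate
Product: 9 triisopropyl[3-(2,4,6-trimethoxyphenyl)prop-1-ynoxy]silane, via lithium dibromoenolate 7 (not isolated), via lithium ynolate 8 (not isolated)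
Conditions: CH2Br2, LiTMP (lithium 2,2,6,6-tetramethylpiperidide), THF, −78 °C; then LiN(SiMe3)2; n-BuLi, −78 → 0 °C; then i-Pr3SiOTf, −78 °C → rt
Reagents that add atoms: dibromomethane, BrCBr; triisopropylsilyl trifluoromethanesulfonate, CC(C)[Si](OS(=O)(=O)C(F)(F)F)(C(C)C)C(C)C
Why: Kowalski ester homologation halted at the ynolate: LiCHBr2 adds to the ester, the dibromoketone enolate 7 undergoes Br/Li exchange and 1,2-shift of the benzylic group to ynolate 8, and the bulky silyl triflate traps 8 on oxygen to give the ynol silyl ether.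

Step 4
Reactants: 4 3-ethoxy-4,4-dimethylcyclobut-2-en-1-one; 9 triisopropyl[3-(2,4,6-trimethoxyphenyl)prop-1-ynoxy]silane
Product: 13 5-ethoxy-6,6-dimethyl-3-(triisopropylsilyloxy)-2-[(2,4,6-trimethoxyphenyl)methyl]cyclohexa-2,4-dien-1-one, via vinylketene 10 (not isolated), via alkenylcyclobutenone 11 (not isolated), via dienylketene 12 (not isolated)
Conditions: PhMe (degassed), 110 °C, sealed tube
Reagents that add atoms: none
Why: On heating, 4 should ring-open (4π, conrotatory) to vinylketene 10, whose C=C=O unit combines with ynol ether 9 in a (2+2) cycloaddition to cyclobutenone 11; 11 reopens reversibly, and only the dienylketene isomer 12 that holds the ketene and the ethoxyalkenyl arm cis on the central double bond can close. The closest known reaction type is the Danheiser annulation of cyclobutenones with siloxyalkynes, here stopped before aromatisation, a variant with thin precedent. Ring B is closed by thermal disrotatory 6π electrocyclisation of 12, the ketene carbon bonding to the CMe2 terminus. No stereocentre is created. The step needs regiocontrol in the (2+2) event and periselectivity over a (4+2) mode: oxygen donation makes the alkyne carbon that carries CH2Ar the nucleophile, so it attacks the electrophilic ketene carbon and the benzyl-bearing carbon ends up between C1=O and C3–OSi, and ketenes engage ynol ethers across their C=C bond. With two methyl groups on the carbon that closes the ring, no proton is available for enolisation to a phenol, so the cascade should end at dienone 13.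

Step 5
Reactants: 13 5-ethoxy-6,6-dimethyl-3-(triisopropylsilyloxy)-2-[(2,4,6-trimethoxyphenyl)methyl]cyclohexa-2,4-dien-1-one
Product: 14 5-hydroxy-6,6-dimethyl-4-[(2,4,6-trimethoxyphenyl)methyl]cyclohex-4-ene-1,3-dione
Conditions: 2 M HCl, THF, rt
Reagents that add atoms: water, O
Why: Acid-catalysed hydrolysis of a vinylogous ester and of a vinylogous silyl ester should unmask both carbonyl groups under conditions that leave the aryl methyl ethers and the methylene bridge untouched.

Step 6
Reactants: 14 5-hydroxy-6,6-dimethyl-4-[(2,4,6-trimethoxyphenyl)methyl]cyclohex-4-ene-1,3-dione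
Product: 16 2-acetyl-3,5-dihydroxy-4,4-dimethyl-6-[(2,4,6-trimethoxyphenyl)methyl]cyclohexa-2,5-dien-1-one, via enol acetate 15 (not isolated)
Conditions: Ac2O, Et3N, CH2Cl2, 0 °C; then DMAP (0.2 equiv), rt
Reagents that add atoms: acetic anhydride, CC(=O)OC(C)=O
Why: O-acetylation of the cyclic 1,3-dione followed by DMAP-catalysed O-to-C acyl transfer (enol ester rearrangement) should place the acetyl group on the only unsubstituted ring carbon, the resulting 2-acyl-1,3-dione enolate being the thermodynamic sink.

Step 7
Reactants: 16 2-acetyl-3,5-dihydroxy-4,4-dimethyl-6-[(2,4,6-trimethoxyphenyl)methyl]cyclohexa-2,5-dien-1-one; 17 propanoyl chloride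
Product: 18 2-acetyl-3,5-dihydroxy-4,4-dimethyl-6-[(2,4,6-trimethoxy-3-propanoylphenyl)methyl]cyclohexa-2,5-dien-1-one
Conditions: SnCl4, CH2Cl2, −20 → 0 °C; 1 M HCl work-up
Reagents that add atoms: none
Why: Friedel–Crafts acylation: the trimethoxyarene is the only carbon nucleophile left (ring B is fully substituted), its two open positions are equivalent by symmetry, the first ketone deactivates the ring against a second acylation, and any enol propanoate formed on ring B is cleaved in the acidic work-up.

Step 8
Reactants: 18 2-acetyl-3,5-dihydroxy-4,4-dimethyl-6-[(2,4,6-trimethoxy-3-propanoylphenyl)methyl]cyclohexa-2,5-dien-1-one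
Product: 19 2-acetyl-6-[(2,4-dihydroxy-6-methoxy-3-propanoylphenyl)methyl]-3,5-dihydroxy-4,4-dimethylcyclohexa-2,5-dien-1-one
Conditions: BCl3 (excess), CH2Cl2, −78 °C → rt; then 1 M HCl
Reagents that add atoms: none
Why: Chelation-directed Lewis-acid ether cleavage: boron bound to the aryl ketone oxygen activates only the two flanking methoxy groups for chloride attack at methyl, so the methoxy para to the ketone (next to the CH2 bridge) should survive, and hydrolysis of the boron chelates releases the target.

Compound list
1 | 2-methylpropanoyl chloride | CC(C)C(Cl)=O | starting material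
2 | ethoxyethyne | CCOC#C | starting material
3 | dimethylketene (2-methylprop-1-en-1-one) | CC(C)=C=O | intermediate
4 | 3-ethoxy-4,4-dimethylcyclobut-2-en-1-one | CCOC1=CC(=O)C1(C)C | intermediate
5 | 2-(2,4,6-trimethoxyphenyl)acetic acid | COc1cc(OC)c(CC(=O)O)c(OC)c1 | starting material
6 | methyl 2-(2,4,6-trimethoxyphenyl)acetate | COC(=O)Cc1c(OC)cc(OC)cc1OC | intermediate
7 | lithium 1,1-dibromo-3-(2,4,6-trimethoxyphenyl)prop-1-en-2-olate | [Li+].COc1cc(OC)c(CC([O-])=C(Br)Br)c(OC)c1 | intermediate
8 | lithium 3-(2,4,6-trimethoxyphenyl)prop-1-yn-1-olate | [Li+].COc1cc(OC)c(CC#C[O-])c(OC)c1 | intermediate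
9 | triisopropyl[3-(2,4,6-trimethoxyphenyl)prop-1-ynoxy]silane | COc1cc(OC)c(CC#CO[Si](C(C)C)(C(C)C)C(C)C)c(OC)c1 | intermediate
10 | 3-ethoxy-4-methylpenta-1,3-dien-1-one | CCOC(C=C=O)=C(C)C | intermediate
11 | racemic 4-(1-ethoxy-2-methylprop-1-en-1-yl)-3-(triisopropylsilyloxy)-2-[(2,4,6-trimethoxyphenyl)methyl]cyclobut-2-en-1-one | CCOC(=C(C)C)C1C(=O)C(Cc2c(OC)cc(OC)cc2OC)=C1O[Si](C(C)C)(C(C)C)C(C)C | intermediate
12 | (3E)-5-ethoxy-6-methyl-3-(triisopropylsilyloxy)-2-[(2,4,6-trimethoxyphenyl)methyl]hepta-1,3,5-trien-1-one (ketene and ethoxyalkenyl arm cis on the C3=C4 bond) | CCOC(=C(C)C)/C=C(O[Si](C(C)C)(C(C)C)C(C)C)\C(Cc1c(OC)cc(OC)cc1OC)=C=O | intermediate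
13 | 5-ethoxy-6,6-dimethyl-3-(triisopropylsilyloxy)-2-[(2,4,6-trimethoxyphenyl)methyl]cyclohexa-2,4-dien-1-one | CCOC1=CC(O[Si](C(C)C)(C(C)C)C(C)C)=C(Cc2c(OC)cc(OC)cc2OC)C(=O)C1(C)C | intermediate
14 | 5-hydroxy-6,6-dimethyl-4-[(2,4,6-trimethoxyphenyl)methyl]cyclohex-4-ene-1,3-dione (enol form of the ring B trione) | COc1cc(OC)c(CC2=C(O)C(C)(C)C(=O)CC2=O)c(OC)c1 | intermediate
15 | 5-hydroxy-6,6-dimethyl-3-oxo-4-[(2,4,6-trimethoxyphenyl)methyl]cyclohexa-1,4-dien-1-yl acetate (representative O-acetyl enol) | CC(=O)OC1=CC(=O)C(Cc2c(OC)cc(OC)cc2OC)=C(O)C1(C)C | intermediate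
16 | 2-acetyl-3,5-dihydroxy-4,4-dimethyl-6-[(2,4,6-trimethoxyphenyl)methyl]cyclohexa-2,5-dien-1-one | COc1cc(OC)c(CC2=C(O)C(C)(C)C(O)=C(C(C)=O)C2=O)c(OC)c1 | intermediate
17 | propanoyl chloride | CCC(Cl)=O | starting material
18 | 2-acetyl-3,5-dihydroxy-4,4-dimethyl-6-[(2,4,6-trimethoxy-3-propanoylphenyl)methyl]cyclohexa-2,5-dien-1-one | CCC(=O)c1c(OC)cc(OC)c(CC2=C(O)C(C)(C)C(O)=C(C(C)=O)C2=O)c1OC | intermediate
19 | 2-acetyl-6-[(2,4-dihydroxy-6-methoxy-3-propanoylphenyl)methyl]-3,5-dihydroxy-4,4-dimethylcyclohexa-2,5-dien-1-one (CNP0241167.0) | CCC(=O)c1c(O)cc(OC)c(CC2=C(O)C(C)(C)C(O)=C(C(C)=O)C2=O)c1O | target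

Total step count: 8. Longest linear sequence: 7 steps (5 → 6 → 9 → 13 → 14 → 16 → 18 → 19, steps 2 to 8); step 1 is a one-step side branch.

Steps most likely to fail

1. Step 4. Vinylketene 10 necessarily has a methyl group cis to the ketene, so it may drain away by 1,5-hydrogen shift or dimerisation before it captures the alkyne. The closure onto the quaternary terminus may also lag behind decomposition of the dienylketene. The fallback sets out from 9 and comes back at 14, building ring B by carbonyl condensation instead of a pericyclic cascade. Acid-catalysed methanolysis of 9 (MeOH, cat. TsOH, CH2Cl2) should give methyl 3-(2,4,6-trimethoxyphenyl)propanoate F1. Crossed Claisen condensation of F1 with methyl 2,2-dimethyl-3-oxobutanoate, enolised at its methyl ketone (LDA in excess, THF, −78 → 0 °C), should give methyl 2,2-dimethyl-3,5-dioxo-7-(2,4,6-trimethoxyphenyl)heptanoate F2. Double deprotonation of F2 (LDA, THF, −78 → 0 °C) puts the terminal carbanion on C6, which should acylate intramolecularly on the ester; acidic work-up then gives trione 14.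

2. Step 3. The arylacetate may be deprotonated at its benzylic carbon by LiCHBr2 or LiTMP faster than the carbenoid adds, and excess alkyllithium may metalate the trimethoxyarene. The fallback sets out from 6 and comes back at 9, reaching the ynolate by oxidation of an acetylide. Reduction of 6 (i-Bu2AlH, CH2Cl2, −78 °C) should give 2-(2,4,6-trimethoxyphenyl)acetaldehyde F3. Corey–Fuchs olefination (CBr4, PPh3, CH2Cl2, 0 °C) should give 2-(3,3-dibromoprop-2-en-1-yl)-1,3,5-trimethoxybenzene F4. n-BuLi (2 equiv, THF, −78 °C) should convert F4 into lithium 3-(2,4,6-trimethoxyphenyl)prop-1-yn-1-ide F5. Oxidation of F5 with LiOOt-Bu (from t-BuOOH and LiN(SiMe3)2, −78 → 0 °C) gives ynolate 8, and i-Pr3SiOTf then gives 9.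

3. Step 8. Once boron is chelated between the new phenoxide and the ketone, cleavage of the second ortho ether may stall, and forcing it may erode the para ether or the methylene bridge. The fallback sets out from 18 and comes back at 19, replacing selective cleavage by exhaustive cleavage and selective re-methylation. BBr3 (excess, CH2Cl2, −78 °C → rt) should give 2-acetyl-3,5-dihydroxy-4,4-dimethyl-6-[(2,4,6-trihydroxy-3-propanoylphenyl)methyl]cyclohexa-2,5-dien-1-one F6. Mono-methylation with Me2SO4 (1 equiv), K2CO3, acetone, rt should then take place at the phenol para to the propanoyl group, which is the most acidic one and is not hydrogen-bonded to the ketone. A dilute HCl work-up hydrolyses any enol methyl ether formed on ring B, leaving 19.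

Further compounds
F1 | step 4 | methyl 3-(2,4,6-trimethoxyphenyl)propanoate | COC(=O)CCc1c(OC)cc(OC)cc1OC
F2 | step 4 | methyl 2,2-dimethyl-3,5-dioxo-7-(2,4,6-trimethoxyphenyl)heptanoate | COC(=O)C(C)(C)C(=O)CC(=O)CCc1c(OC)cc(OC)cc1OC
F3 | step 3 | 2-(2,4,6-trimethoxyphenyl)acetaldehyde | O=CCc1c(OC)cc(OC)cc1OC
F4 | step 3 | 2-(3,3-dibromoprop-2-en-1-yl)-1,3,5-trimethoxybenzene | COc1cc(OC)c(CC=C(Br)Br)c(OC)c1
F5 | step 3 | lithium 3-(2,4,6-trimethoxyphenyl)prop-1-yn-1-ide | [Li]C#CCc1c(OC)cc(OC)cc1OC
F6 | step 8 | 2-acetyl-3,5-dihydroxy-4,4-dimethyl-6-[(2,4,6-trihydroxy-3-propanoylphenyl)methyl]cyclohexa-2,5-dien-1-one | CCC(=O)c1c(O)cc(O)c(CC2=C(O)C(C)(C)C(O)=C(C(C)=O)C2=O)c1O
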